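**Retrosynthetic overview**

1. Flavan numbering is used throughout: O1, C2–C4 and C4a–C8a for rings A and C, primed atoms for ring B, and ring D for the dimethylpyran on O4'/C5'. Structural feature: C2 is the benzylic carbon on C1' of ring B, para to O4'. It is joined through C3–C4–C4a–C8a to the ring A oxygen O1. While O4' still carries hydrogen, C2 can be flattened to a para-quinone methide (C2=C1', C4'=O) and taken up again by O1.
2. Disconnections:
   - the O3'/O7 MOM ethers;
   - ring D (O4'–CMe2 and C5'–CH=), back to the 4'-phenol and 3-chloro-3-methylbut-1-yne;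
   - ring C at O1–C2, back to a racemic 1,3-diarylpropan-1-ol;
   - C4–C4a by Heck arylation–isomerisation, and C2–C3 by vinyl Grignard addition;
   - the C2' prenyl group (3-methylbut-2-enyl) by an O3'-to-C2' Claisen shift on 3,4-dihydroxybenzaldehyde.
3. Ring order: rings A and B are bought. Ring C closes in step 11 and sets C2. Ring D closes in step 13.
4. Protecting groups: O4' carries a fluoride-labile TIPS group (Si(i-Pr)3) until just before ring C closure. O3' and O7 carry non-migrating MOM ethers (CH2OCH3), so that O4' is the only phenol open to propargylation. The MOM ethers are removed at the end without protic acid, because C2–O1, the prenyl/3'-OH pair and the chromene are acid-sensitive.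

Key step: step 11

Assumption: the sense of induction of a BINOL-derived phosphoric acid on this substrate cannot be predicted with confidence, so the catalyst enantiomer that leads to the 2R series is chosen by a first trial.

**Step 1**
Reactants: 1 2-methylbut-3-en-2-ol
Product: 3 tert-butyl 2-methylbut-3-en-2-yl carbonate, via lithium alkoxide 2 (not isolated)
Conditions: n-BuLi, THF, −78 to 0 °C; then Boc2O, 0 °C to rt; H2O
Reagents that add atoms: di-tert-butyl dicarbonate (Boc2O), CC(C)(C)OC(=O)OC(=O)OC(C)(C)C
Why: Acylation of a lithium alkoxide with a dicarbonate, in which the hindered tertiary alcohol is first turned into alkoxide 2 and this attacks Boc2O to give the mixed carbonate that serves as the ionisable 1,1-dimethylallyl donor of step 3.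

**Step 2**
Reactants: 4 3,4-dihydroxybenzaldehyde
Product: 5 3-hydroxy-4-(triisopropylsilyloxy)benzaldehyde
Conditions: i-Pr3SiCl (1.0 equiv), Et3N (1.05 equiv), DMF, −10 to 0 °C
Reagents that add atoms: chlorotriisopropylsilane, CC(C)[Si](Cl)(C(C)C)C(C)C
Why: Acidity-guided monosilylation, in which the 4-OH para to the formyl group is the only phenol ionised by one equivalent of Et3N and should therefore be silylated first, while i-Pr3Si is preferred to smaller silyl groups because its O4-to-O3 shift in a catechol monoether is slow.

**Step 3**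
Reactants: 5 3-hydroxy-4-(triisopropylsilyloxy)benzaldehyde + 3 tert-butyl 2-methylbut-3-en-2-yl carbonate
Product: 6 3-(2-methylbut-3-en-2-yloxy)-4-(triisopropylsilyloxy)benzaldehyde
Conditions: Pd(PPh3)4 (3 mol%), THF, 0 °C to rt
Reagents that add atoms: none
Why: Tsuji–Trost-type decarboxylative O-allylation, in which zerovalent palladium ionises 3 to a 1,1-dimethyl-π-allyl complex, CO2 and tert-butoxide, the butoxide takes the 3-OH proton, and the phenoxide attacks the more substituted allyl terminus under kinetic control, giving the tertiary ether without stoichiometric base that could move the silyl group.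

**Step 4**
Reactants: 6 3-(2-methylbut-3-en-2-yloxy)-4-(triisopropylsilyloxy)benzaldehyde
Product: 8 3-hydroxy-2-prenyl-4-(triisopropylsilyloxy)benzaldehyde, via ortho-dienone 7 (not isolated)
Conditions: xylenes, 130 °C, argon, base-washed glassware
Reagents that add atoms: none
Why: Aromatic Claisen rearrangement, in which the [3,3] shift from O3 can be completed only at C2 because C4 bears oxygen, the allyl inversion turns the 1,1-dimethylallyl ether into the linear prenyl group, and dienone 7 enolises to the phenol.

**Step 5**
Reactants: 8 3-hydroxy-2-prenyl-4-(triisopropylsilyloxy)benzaldehyde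
Product: 9 3-(methoxymethoxy)-2-prenyl-4-(triisopropylsilyloxy)benzaldehyde
Conditions: MOMCl, i-Pr2NEt, n-Bu4NI (cat.), CH2Cl2, 0 to 40 °C
Reagents that add atoms: chloromethyl methyl ether (MOMCl), COCCl
Why: MOM ether formation (O-alkylation with an α-chloro ether) under a non-ionising amine base caps O3' with a group that cannot wander to O4', so that O4' is later the only free phenol of ring B and no free catechol ever meets acid, copper or air.

**Step 6**
Reactants: 9 3-(methoxymethoxy)-2-prenyl-4-(triisopropylsilyloxy)benzaldehyde
Product: 10 rac-1-[3-(methoxymethoxy)-2-prenyl-4-(triisopropylsilyloxy)phenyl]prop-2-en-1-ol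
Conditions: CH2=CHMgBr, THF, −78 to −20 °C; H2O/NH4Cl
Reagents that add atoms: vinylmagnesium bromide, C=C[Mg]Br
Why: Grignard 1,2-addition to the aldehyde forms C2–C3 and gives the future C2 carbinol as a racemate, which is of no consequence because this centre is flattened in step 11.

**Step 7**
Reactants: 11 4-iodoresorcinol
Product: 12 2-iodo-5-(methoxymethoxy)phenol
Conditions: MOMCl (1.0 equiv), i-Pr2NEt, CH2Cl2, −20 to 0 °C
Reagents that add atoms: chloromethyl methyl ether (MOMCl), COCCl
Why: Sterically guided mono-O-alkylation, in which the hydroxyl next to iodine is shielded and engaged in an O–H···I contact, so that one equivalent of MOMCl should go mainly to the hydroxyl para to iodine (the future O7), with the regioisomer and the bis-ether removable by chromatography at this cheap first stage.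

**Step 8**
Reactants: 10 rac-1-[3-(methoxymethoxy)-2-prenyl-4-(triisopropylsilyloxy)phenyl]prop-2-en-1-ol + 12 2-iodo-5-(methoxymethoxy)phenol
Product: 14 3-[2-hydroxy-4-(methoxymethoxy)phenyl]-1-[3-(methoxymethoxy)-2-prenyl-4-(triisopropylsilyloxy)phenyl]propan-1-one, via enol 13 (not isolated)
Conditions: Pd(OAc)2 (5 mol%), n-Bu4NCl, NaHCO3, DMF (degassed), 50 °C
Reagents that add atoms: none
Why: Heck arylation of an allylic alcohol under Jeffery conditions, in which the arylpalladium species delivers its aryl group to the terminal CH2 (C4–C4a bond), β-hydride elimination runs towards the carbinol C–H, and enol 13 tautomerises to the saturated ketone, while the trisubstituted prenyl alkene is too hindered to insert.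

**Step 9**
Reactants: 14 3-[2-hydroxy-4-(methoxymethoxy)phenyl]-1-[3-(methoxymethoxy)-2-prenyl-4-(triisopropylsilyloxy)phenyl]propan-1-one
Product: 15 rac-3-[2-hydroxy-4-(methoxymethoxy)phenyl]-1-[3-(methoxymethoxy)-2-prenyl-4-(triisopropylsilyloxy)phenyl]propan-1-ol
Conditions: NaBH4, THF/MeOH, 0 °C
Reagents that add atoms: none
Why: Borohydride reduction of the aryl ketone, drawn from its open form even if part of 14 rests as the cyclic hemiketal with O1, gives the racemic benzylic alcohol, and the MOM ethers, the silyl ether and the alkene are inert to NaBH4.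

**Step 10**
Reactants: 15 rac-3-[2-hydroxy-4-(methoxymethoxy)phenyl]-1-[3-(methoxymethoxy)-2-prenyl-4-(triisopropylsilyloxy)phenyl]propan-1-ol
Product: 16 rac-1-[4-hydroxy-3-(methoxymethoxy)-2-prenylphenyl]-3-[2-hydroxy-4-(methoxymethoxy)phenyl]propan-1-ol
Conditions: n-Bu4NF/AcOH (1:1), THF, 0 °C; pH 7 buffer, plug of neutral Al2O3
Reagents that add atoms: none
Why: Fluoride-induced cleavage of the aryl silyl ether, buffered with AcOH so that the liberated para-hydroxybenzyl alcohol sees neither free phenoxide nor acid, unmasks O4' while the MOM ethers stay in place.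

**Step 11**
Reactants: 16 rac-1-[4-hydroxy-3-(methoxymethoxy)-2-prenylphenyl]-3-[2-hydroxy-4-(methoxymethoxy)phenyl]propan-1-ol
Product: 18 (2R)-4'-hydroxy-3',7-bis(methoxymethoxy)-2'-prenylflavan, via para-quinone methide 17 (not isolated)
Conditions: 3,3'-bis(2,4,6-triisopropylphenyl)-1,1'-binaphthyl-2,2'-diyl hydrogen phosphate (TRIP, 10 mol%, enantiomer chosen for the required face of C2), 5 Å molecular sieves, toluene (0.02 M), −20 °C; cold filtration through NaHCO3/Celite
Reagents that add atoms: none
Why: Proposed new method: the phosphoric acid protonates the benzylic hydroxyl of either enantiomer of 16 while its phosphoryl oxygen takes up the 4'-OH proton, so that water leaves and both antipodes merge into one planar, neutral para-quinone methide 17 (C2=C1', C4'=O), to which the ring A phenol O1 then adds in a 1,6-sense with rearomatisation of ring B. The closest known reaction type is the chiral phosphoric acid-catalysed enantioselective 1,6-addition of carbon, sulfur and nitrogen nucleophiles to para-quinone methides generated in situ from racemic para-hydroxybenzyl alcohols; what has not been shown is an intramolecular phenol oxygen adding to a methide that carries a primary alkyl chain with abstractable C3 hydrogens. Ring C closes in a 6-exo-trig mode, because the attacked C2=C1' double bond lies outside the forming O1–C8a–C4a–C4–C3–C2 ring. C2 is the only new stereocentre, and its configuration is set by the catalyst, which holds the methide through P–OH···O4' and the nucleophile through P=O···H–O1 within the pocket of its 3,3'-aryl groups and so leaves one face of C2 open. The step needs a single methide geometry, O- over C-attack and cyclisation over side reactions: allylic strain with the C2' prenyl group turns the C3 chain towards C6'–H (E geometry), the only ring A carbon within reach (C5) is meta to both oxygens and unactivated, the merely hydrogen-bonded methide is too weak an electrophile for the prenyl double bond, and tautomerisation to the styrene is reversible under the same acid. Low temperature, sieves, high dilution and a cold non-basic quench are needed because 18 still carries the free 4'-OH and can reopen.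

**Step 12**
Reactants: 18 (2R)-4'-hydroxy-3',7-bis(methoxymethoxy)-2'-prenylflavan + 19 3-chloro-3-methylbut-1-yne
Product: 20 (2R)-3',7-bis(methoxymethoxy)-4'-(2-methylbut-3-yn-2-yloxy)-2'-prenylflavan
Conditions: CuCl2·2H2O (1 mol%), DBU (1.2 equiv), MeCN, −10 to 0 °C, argon
Reagents that add atoms: none
Why: Copper-catalysed propargylic etherification of a phenol with a tertiary propargylic chloride, by way of a copper acetylide that loses chloride, in which O4' is the only free hydroxyl of 18 and the short contact with DBU at or below 0 °C is meant to cap it before the 4'-phenoxide can expel O1 from C2.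

**Step 13**
Reactants: 20 (2R)-3',7-bis(methoxymethoxy)-4'-(2-methylbut-3-yn-2-yloxy)-2'-prenylflavan
Product: 23 (2R)-7-(methoxymethoxy)-2-[8-(methoxymethoxy)-2,2-dimethyl-7-prenyl-2H-chromen-6-yl]chroman, via ortho-allenylphenol 21 (not isolated), via ortho-quinone methide 22 (not isolated)
Conditions: o-xylene, 140 °C, argon
Reagents that add atoms: none
Why: Aryl propargyl ether Claisen cascade, in which the [3,3] shift can be completed only at C5' because C3' bears oxygen, enolisation gives allenylphenol 21, a 1,5-hydrogen shift gives ortho-quinone methide 22, and oxa-6π electrocyclisation closes ring D, all under neutral conditions that leave C2 untouched.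

**Step 14**
Reactants: 23 (2R)-7-(methoxymethoxy)-2-[8-(methoxymethoxy)-2,2-dimethyl-7-prenyl-2H-chromen-6-yl]chroman
Product: 25 (2R)-2-[8-hydroxy-2,2-dimethyl-7-prenyl-2H-chromen-6-yl]chroman-7-ol, via bis(trimethylsilyl) ether 24 (not isolated)
Conditions: Me3SiOTf, 2,2'-bipyridyl, MeCN, 0 °C to rt; then H2O
Reagents that add atoms: none
Why: Cleavage of aromatic MOM ethers with a silyl triflate buffered by 2,2'-bipyridyl, a known method that runs through the aryl silyl ethers 24 and their hydrolysis and spares trityl-type ethers, is chosen because protic acid could ionise the C2–O1 bond, add the freed 3'-OH to the prenyl group or attack the chromene.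

**Compound list**

1 | 2-methylbut-3-en-2-ol | C=CC(C)(C)O | starting material
2 | lithium 2-methylbut-3-en-2-olate (not isolated) | [Li+].[O-]C(C)(C)C=C | intermediate
3 | tert-butyl 2-methylbut-3-en-2-yl carbonate | C=CC(C)(C)OC(=O)OC(C)(C)C | intermediate
4 | 3,4-dihydroxybenzaldehyde | O=Cc1ccc(O)c(O)c1 | starting material
5 | 3-hydroxy-4-(triisopropylsilyloxy)benzaldehyde | O=Cc1ccc(O[Si](C(C)C)(C(C)C)C(C)C)c(O)c1 | intermediate
6 | 3-(2-methylbut-3-en-2-yloxy)-4-(triisopropylsilyloxy)benzaldehyde | O=Cc1ccc(O[Si](C(C)C)(C(C)C)C(C)C)c(OC(C)(C)C=C)c1 | intermediate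
7 | rac-5-oxo-6-prenyl-4-(triisopropylsilyloxy)cyclohexa-1,3-diene-1-carbaldehyde (not isolated) | O=CC1=CC=C(O[Si](C(C)C)(C(C)C)C(C)C)C(=O)C1CC=C(C)C | intermediate
8 | 3-hydroxy-2-prenyl-4-(triisopropylsilyloxy)benzaldehyde | O=Cc1ccc(O[Si](C(C)C)(C(C)C)C(C)C)c(O)c1CC=C(C)C | intermediate
9 | 3-(methoxymethoxy)-2-prenyl-4-(triisopropylsilyloxy)benzaldehyde | O=Cc1ccc(O[Si](C(C)C)(C(C)C)C(C)C)c(OCOC)c1CC=C(C)C | intermediate
10 | rac-1-[3-(methoxymethoxy)-2-prenyl-4-(triisopropylsilyloxy)phenyl]prop-2-en-1-ol | C=CC(O)c1ccc(O[Si](C(C)C)(C(C)C)C(C)C)c(OCOC)c1CC=C(C)C | intermediate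
11 | 4-iodoresorcinol (4-iodobenzene-1,3-diol) | Oc1ccc(I)c(O)c1 | starting material
12 | 2-iodo-5-(methoxymethoxy)phenol | COCOc1ccc(I)c(O)c1 | intermediate
13 | 3-[2-hydroxy-4-(methoxymethoxy)phenyl]-1-[3-(methoxymethoxy)-2-prenyl-4-(triisopropylsilyloxy)phenyl]prop-1-en-1-ol (not isolated) | OC(=CCc1ccc(OCOC)cc1O)c1ccc(O[Si](C(C)C)(C(C)C)C(C)C)c(OCOC)c1CC=C(C)C | intermediate
14 | 3-[2-hydroxy-4-(methoxymethoxy)phenyl]-1-[3-(methoxymethoxy)-2-prenyl-4-(triisopropylsilyloxy)phenyl]propan-1-one | O=C(CCc1ccc(OCOC)cc1O)c1ccc(O[Si](C(C)C)(C(C)C)C(C)C)c(OCOC)c1CC=C(C)C | intermediate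
15 | rac-3-[2-hydroxy-4-(methoxymethoxy)phenyl]-1-[3-(methoxymethoxy)-2-prenyl-4-(triisopropylsilyloxy)phenyl]propan-1-ol | OC(CCc1ccc(OCOC)cc1O)c1ccc(O[Si](C(C)C)(C(C)C)C(C)C)c(OCOC)c1CC=C(C)C | intermediate
16 | rac-1-[4-hydroxy-3-(methoxymethoxy)-2-prenylphenyl]-3-[2-hydroxy-4-(methoxymethoxy)phenyl]propan-1-ol | CC(C)=CCc1c(C(O)CCc2ccc(OCOC)cc2O)ccc(O)c1OCOC | intermediate
17 | (E)-4-{3-[2-hydroxy-4-(methoxymethoxy)phenyl]propylidene}-2-(methoxymethoxy)-3-prenylcyclohexa-2,5-dien-1-one (not isolated) | CC(C)=CCC1=C(OCOC)C(=O)C=C/C1=C\CCc1ccc(OCOC)cc1O | intermediate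
18 | (2R)-4'-hydroxy-3',7-bis(methoxymethoxy)-2'-prenylflavan | CC(C)=CCc1c([C@H]2CCc3ccc(OCOC)cc3O2)ccc(O)c1OCOC | intermediate
19 | 3-chloro-3-methylbut-1-yne | C#CC(C)(C)Cl | starting material
20 | (2R)-3',7-bis(methoxymethoxy)-4'-(2-methylbut-3-yn-2-yloxy)-2'-prenylflavan | CC(C)=CCc1c([C@H]2CCc3ccc(OCOC)cc3O2)ccc(OC(C)(C)C#C)c1OCOC | intermediate
21 | (2R)-4'-hydroxy-3',7-bis(methoxymethoxy)-5'-(3-methylbuta-1,2-dienyl)-2'-prenylflavan (not isolated) | CC(C)=CCc1c([C@H]2CCc3ccc(OCOC)cc3O2)cc(C=C=C(C)C)c(O)c1OCOC | intermediate
22 | 2-(methoxymethoxy)-4-[(2R)-7-(methoxymethoxy)chroman-2-yl]-6-(3-methylbut-2-enylidene)-3-prenylcyclohexa-2,4-dien-1-one (not isolated) | CC(C)=CCC1=C(OCOC)C(=O)C(=CC=C(C)C)C=C1[C@H]1CCc2ccc(OCOC)cc2O1 | intermediate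
23 | (2R)-7-(methoxymethoxy)-2-[8-(methoxymethoxy)-2,2-dimethyl-7-prenyl-2H-chromen-6-yl]chroman | CC(C)=CCc1c([C@H]2CCc3ccc(OCOC)cc3O2)cc2c(c1OCOC)OC(C)(C)C=C2 | intermediate
24 | (2R)-7-(trimethylsilyloxy)-2-[2,2-dimethyl-7-prenyl-8-(trimethylsilyloxy)-2H-chromen-6-yl]chroman (not isolated) | CC(C)=CCc1c([C@H]2CCc3ccc(O[Si](C)(C)C)cc3O2)cc2c(c1O[Si](C)(C)C)OC(C)(C)C=C2 | intermediate
25 | (2R)-2-[8-hydroxy-2,2-dimethyl-7-prenyl-2H-chromen-6-yl]chroman-7-ol | CC(C)=CCc1c([C@H]2CCc3ccc(O)cc3O2)cc2c(c1O)OC(C)(C)C=C2 | target

**Step count**

Total step count: 14.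
Longest linear sequence: 12 steps, from 4 to 25 through steps 2–6 and 8–14. Steps 1 and 7 are one-step side branches.

**The three steps most likely to fail**

**Step 11** is the one step beyond known chemistry. Four things may go wrong.
- Ionisation of the secondary alkyl aryl carbinol may be too slow at the temperature at which 18 is configurationally safe.
- The methide may drain away, either by loss of a C3 proton to the styrene or by intermolecular capture to oligomers.
- Facial discrimination may be poor, because the nucleophile hangs on a flexible two-carbon tether.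
- Reversible reopening of ring C may erode the enantiomeric purity.

The fallback uses known chemistry and sets out from ketone 14. Noyori asymmetric transfer hydrogenation (RuCl[(S,S)-TsDPEN](p-cymene), HCO2H/Et3N, rt) should give (S)-3-[2-hydroxy-4-(methoxymethoxy)phenyl]-1-[3-(methoxymethoxy)-2-prenyl-4-(triisopropylsilyloxy)phenyl]propan-1-ol F1. Intramolecular Mitsunobu etherification (PPh3, DIAD, THF, 0 °C) then closes O1–C2 with inversion to (2R)-3',7-bis(methoxymethoxy)-2'-prenyl-4'-(triisopropylsilyloxy)flavan F2. Buffered desilylation (n-Bu4NF/AcOH, THF, 0 °C) returns to the route at 18.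

**Step 12.** The 4'-phenoxide formed by DBU may push O1 out of C2 (retro-1,6-addition) and reclose without control. Enantiomeric purity would then leak away, and slow alkylation next to the 3'-MOM group would lengthen this exposure. The fallback sets out from 18 and replaces the base-mediated substitution by a redox condensation that needs no external base. This is a Mitsunobu etherification with 2-methylbut-3-yn-2-ol (PPh3, DIAD, toluene, 0 °C). It comes back to the route directly at 20 and makes no new compound (entry F0).

**Step 14.** Three things may go wrong.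
- Electrophilic silicon or the released methoxymethyl fragment may attack the electron-rich chromene double bond.
- Cleavage of the hindered 3'-acetal may lag behind.
- Ionisation of C2–O1 may erode the configuration. The ring D oxygen, held in conjugation with ring B, would assist it.

The fallback changes the order of events and sets out from 20. In 20 no chromene exists yet, and O4' carries a bulky tertiary alkyl group twisted out of conjugation. MOM cleavage at this stage (Me3SiOTf, 2,2'-bipyridyl, MeCN, 0 °C; then H2O) should give (2R)-7,3'-dihydroxy-4'-(2-methylbut-3-yn-2-yloxy)-2'-prenylflavan F3. Neutral thermolysis (o-xylene, 140 °C) then runs the propargyl Claisen–electrocyclisation cascade as the last operation and comes back to the route at 25.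

**Further compounds**

F1 | step 11 | (S)-3-[2-hydroxy-4-(methoxymethoxy)phenyl]-1-[3-(methoxymethoxy)-2-prenyl-4-(triisopropylsilyloxy)phenyl]propan-1-ol | O[C@@H](CCc1ccc(OCOC)cc1O)c1ccc(O[Si](C(C)C)(C(C)C)C(C)C)c(OCOC)c1CC=C(C)C
F2 | step 11 | (2R)-3',7-bis(methoxymethoxy)-2'-prenyl-4'-(triisopropylsilyloxy)flavan | CC(C)=CCc1c([C@H]2CCc3ccc(OCOC)cc3O2)ccc(O[Si](C(C)C)(C(C)C)C(C)C)c1OCOC
F0 | step 12 | none | none
F3 | step 14 | (2R)-7,3'-dihydroxy-4'-(2-methylbut-3-yn-2-yloxy)-2'-prenylflavan | CC(C)=CCc1c([C@H]2CCc3ccc(O)cc3O2)ccc(OC(C)(C)C#C)c1O
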